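**Plan**

- Numbering: ring B is O1–C2–C3–C4–C4a–C8a, ring A is C4a–C5–C6–C7–C8–C8a, and C8 carries the side chain C9(Ph)–C10–C11O2H. The target is drawn as its 4-enol-5,7-dione tautomer.
- Retrosynthetic cuts, in order: O7–C11 (the acid is masked as an enol lactone on O7), C6–prenyl, C8–C9, then C2–C3 of ring B, then C4a–C4 and C6–CH2(cyclobutyl) on a phloroglucinol ring.
- Forward: ring A is phloroglucinol and the cyclobutane comes intact from (−)-verbenone. The two are joined at C6, ring B is closed through C2–C3, a lactone ring is built on O7/C8, ring A is dearomatised at C6, and the lactone is opened.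
- Enabling feature: C2 is the O–CH2 carbon of an ethyl ether on O1, the only ring A oxygen para to C6, and it lies ortho to the C4 acyl group. A carbene at C3 therefore meets exactly one ether-activated C–H bond at six-ring distance.
- Stereochemistry: cyclobutane centres from verbenone; C2 and C3 from the chiral dirhodium carboxylate (cis by kinetic control); C9 from an (S)-prolinol silyl ether iminium catalyst; C6 from a chiral palladium allyl catalyst.

Key step: step 14

Assumption: the enantiomers of Rh2(PTTL)4 and the DACH-phenyl Trost ligand that give the 2R,3S and 6R configurations are the ones used; each is equally available in both mirror-image forms.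

Abbreviation: CbCH2 = {[(1R,3S)-2,2-dimethyl-3-(prop-1-en-2-yl)cyclobutyl]methyl}; full names are in the compound list.

**Route**

Step 1
Reactants: 1 (1S,5S)-(−)-verbenone
Product: 2 (1S,3R)-3-acetyl-2,2-dimethylcyclobutane-1-carboxylic acid
Conditions: RuCl3·xH2O (2 mol%), NaIO4 (4.2 equiv), EtOAc/MeCN/H2O, rt
Reagents that add atoms: sodium periodate [Na+].[O-]I(=O)(=O)=O; water O
Why: RuO4 formed in situ cleaves the enone C=C and the resulting α-keto acid is decarboxylated oxidatively (ruthenium tetroxide oxidative cleavage), which leaves both ring stereocentres of verbenone untouched as the cis keto acid.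

Step 2
Reactants: 2 (1S,3R)-3-acetyl-2,2-dimethylcyclobutane-1-carboxylic acid
Product: 3 (1S,3S)-2,2-dimethyl-3-(prop-1-en-2-yl)cyclobutane-1-carboxylic acid
Conditions: Ph3PCH3Br (2.5 equiv), KOtBu (3.5 equiv), THF, 0 °C → rt; then 1 M HCl
Reagents that add atoms: methyltriphenylphosphonium bromide C[P+](c1ccccc1)(c1ccccc1)c1ccccc1.[Br-]
Why: Wittig methylenation of the methyl ketone on the carboxylate salt should keep the cis ring because the carboxylate α-hydrogen is not acidic and enolisation of the ketone towards the strained ring carbon is slow.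

Step 3
Reactants: 3 (1S,3S)-2,2-dimethyl-3-(prop-1-en-2-yl)cyclobutane-1-carboxylic acid
Product: 4 [(1S,3S)-2,2-dimethyl-3-(prop-1-en-2-yl)cyclobutyl]methanol
Conditions: LiAlH4, THF, 0 °C → rt; H2O/NaOH work-up
Reagents that add atoms: none
Why: Hydride reduction of a carboxylic acid to the primary alcohol with LiAlH4 leaves the isolated alkene and both stereocentres alone.

Step 4
Reactants: 4 [(1S,3S)-2,2-dimethyl-3-(prop-1-en-2-yl)cyclobutyl]methanol
Product: 5 (1S,3S)-1-(iodomethyl)-2,2-dimethyl-3-(prop-1-en-2-yl)cyclobutane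
Conditions: PPh3, I2, imidazole, CH2Cl2, 0 °C → rt
Reagents that add atoms: iodine II
Why: Appel iodination proceeds by SN2 displacement at the primary carbon under non-acidic conditions, so neither the ring centres nor the isopropenyl group are touched.

Step 5
Reactants: 6 phloroglucinol
Product: 7 5-ethoxybenzene-1,3-diol
Conditions: EtOH, dry HCl, 70 °C, stopped at partial conversion
Reagents that add atoms: ethanol CCO
Why: Acid-catalysed etherification of phloroglucinol through its keto tautomer gives the mono-ether, and because the three oxygens are equivalent any single ethylation defines the oxygen that becomes O1.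

Step 6
Reactants: 7 5-ethoxybenzene-1,3-diol
Product: 8 1-ethoxy-3,5-bis(methoxymethoxy)benzene
Conditions: MOMCl (2.5 equiv), i-Pr2NEt, CH2Cl2, 0 °C → rt
Reagents that add atoms: chloromethyl methyl ether COCCl
Why: O-alkylation of both phenols with the reactive α-chloro ether (Williamson-type etherification) installs two groups that direct the later ring metalations.

Step 7
Reactants: 8 1-ethoxy-3,5-bis(methoxymethoxy)benzene
Product: 10 2-bromo-5-ethoxy-1,3-bis(methoxymethoxy)benzene, via aryllithium 9 (not isolated)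
Conditions: n-BuLi, THF, 0 °C; BrCH2CH2Br, −78 °C → rt
Reagents that add atoms: 1,2-dibromoethane BrCCBr
Why: Directed ortho-metalation occurs at the carbon flanked by the two chelating methoxymethoxy groups, which is the position para to the ethoxy group, and the aryllithium is brominated by 1,2-dibromoethane.

Step 8
Reactants: 5 (1S,3S)-1-(iodomethyl)-2,2-dimethyl-3-(prop-1-en-2-yl)cyclobutane; 10 2-bromo-5-ethoxy-1,3-bis(methoxymethoxy)benzene
Product: 13 2-(CbCH2)-5-ethoxy-1,3-bis(methoxymethoxy)benzene, via alkyllithium 11 (not isolated), via alkylzinc chloride 12 (not isolated)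
Conditions: 5, t-BuLi (2.1 equiv), Et2O, −78 °C; ZnCl2, THF, −78 °C → rt; then 10, Pd(OAc)2 (3 mol%), SPhos (6 mol%), THF, 50 °C
Reagents that add atoms: none
Why: Negishi coupling of a primary alkylzinc with a hindered, electron-rich aryl bromide is well served by a bulky biaryl phosphine on palladium and forms the C6–CH2 bond without an acid-sensitive or epimerisable intermediate.

Step 9
Reactants: 13 2-(CbCH2)-5-ethoxy-1,3-bis(methoxymethoxy)benzene
Product: 15 1-[3-(CbCH2)-6-ethoxy-2,4-bis(methoxymethoxy)phenyl]propan-1-one, via aryllithium 14 (not isolated)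
Conditions: n-BuLi, THF, 0 °C; EtC(O)N(OMe)Me, −78 → 0 °C; AcOH
Reagents that add atoms: N-methoxy-N-methylpropanamide CCC(=O)N(C)OC
Why: A second directed ortho-metalation can only occur at the two equivalent ring positions between a methoxymethoxy and the ethoxy group, and acylation with the Weinreb amide stops at the ketone through its stable chelate.

Step 10
Reactants: 15 1-[3-(CbCH2)-6-ethoxy-2,4-bis(methoxymethoxy)phenyl]propan-1-one
Product: 16 1-[3-(CbCH2)-6-ethoxy-2,4-dihydroxyphenyl]propan-1-one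
Conditions: ZnBr2 (2 equiv), n-PrSH (4 equiv), CH2Cl2, 0 °C → rt
Reagents that add atoms: none
Why: Lewis acid and thiol acetal exchange removes both methoxymethyl ethers without protic acid, which could protonate the isopropenyl group and expand the cyclobutane.

Step 11
Reactants: 16 1-[3-(CbCH2)-6-ethoxy-2,4-dihydroxyphenyl]propan-1-one
Product: 17 1-[2,4-bis(tert-butyldimethylsilyloxy)-3-(CbCH2)-6-ethoxyphenyl]propan-1-one
Conditions: TBSOTf (2.5 equiv), 2,6-lutidine, CH2Cl2, −20 °C → rt
Reagents that add atoms: tert-butyldimethylsilyl triflate CC(C)(C)[Si](C)(C)OS(=O)(=O)C(F)(F)F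
Why: Silylation with the silyl triflate reaches even the hydrogen-bonded, hindered O5–H, and the silyl ethers are chosen because they offer the later carbene no C–H bond at six-ring distance and can be removed by fluoride without base.

Step 12
Reactants: 17 1-[2,4-bis(tert-butyldimethylsilyloxy)-3-(CbCH2)-6-ethoxyphenyl]propan-1-one
Product: 19 1-[2,4-bis(tert-butyldimethylsilyloxy)-3-(CbCH2)-6-ethoxyphenyl]-4,4,4-trifluoro-2-methylbutane-1,3-dione, via lithium enolate 18 (not isolated)
Conditions: LiN(SiMe3)2, THF, −78 °C; CF3CO2CH2CF3; aq. HCl work-up, crude product used directly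
Reagents that add atoms: 2,2,2-trifluoroethyl trifluoroacetate O=C(OCC(F)(F)F)C(F)(F)F
Why: Claisen-type trifluoroacetylation of the kinetic lithium enolate activates the propionyl α-carbon for diazo transfer, and at −78 °C the silyl ethers should stay in place.

Step 13
Reactants: 19 1-[2,4-bis(tert-butyldimethylsilyloxy)-3-(CbCH2)-6-ethoxyphenyl]-4,4,4-trifluoro-2-methylbutane-1,3-dione
Product: 20 2-diazo-1-[2,4-bis(tert-butyldimethylsilyloxy)-3-(CbCH2)-6-ethoxyphenyl]propan-1-one
Conditions: MsN3, Et3N, H2O (1 equiv), MeCN, rt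
Reagents that add atoms: methanesulfonyl azide CS(=O)(=O)N=[N+]=[N-]
Why: Regitz diazo transfer to the 1,3-diketone is followed by loss of the trifluoroacetyl group onto the sulfonamide nitrogen (detrifluoroacetylative diazo transfer), which gives the α-methyl α-diazoketone under mild base.

Step 14
Reactants: 20 2-diazo-1-[2,4-bis(tert-butyldimethylsilyloxy)-3-(CbCH2)-6-ethoxyphenyl]propan-1-one
Product: 21 (2R,3S)-5,7-bis(tert-butyldimethylsilyloxy)-6-(CbCH2)-2,3-dimethylchroman-4-one
Conditions: dirhodium tetrakis[N-phthaloyl-tert-leucinate], Rh2(PTTL)4 (1 mol%, using the enantiomer that gives 21), CH2Cl2, −40 → 0 °C, slow addition of 20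
Reagents that add atoms: none
Why: The dirhodium carboxylate takes up the diazo carbon of 20 and expels N2 to give an electrophilic rhodium carbene at C3, which inserts into one C–H bond of the O1–CH2 group through a concerted, asynchronous three-centre transition state with hydride-shift character, the ether oxygen stabilising the partial positive charge at C2. The closest known reaction is the chiral dirhodium carboxylate-catalysed intramolecular C–H insertion of 1-(2-alkoxyphenyl)-2-diazopropan-1-ones to cis-2,3-disubstituted chroman-4-ones. Ring B closes by C2–C3 bond formation in a 1,6-insertion mode (carbene carbon and C–H carbon joined through C4, C4a, C8a and O1), the only closure on offer because the methyl C–H of the ethyl group would require a seven-membered ring. C2 is controlled by the N-phthaloyl-tert-leucinate ligand sphere, which selects one of the two diastereotopic methylene hydrogens, and C3 is set in the same bond-forming event with its methyl cis to the C2 methyl as the kinetic outcome of the compact transition state. The step needs insertion to win over 1,2-hydride shift from the C3 methyl, over ylide formation at O1 or O5 and over cyclopropanation of the isopropenyl group: the bulky carboxylate at low temperature disfavours the hydride shift, an ethyl or silyl group on oxygen gives no productive ylide rearrangement and the silyl ethers offer no C–H bond within reach, and the alkene is too remote for an intramolecular reaction. Because the ethyl group sits on the one oxygen para to C6, the regiochemistry of ring B needs no further control.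

Step 15
Reactants: 21 (2R,3S)-5,7-bis(tert-butyldimethylsilyloxy)-6-(CbCH2)-2,3-dimethylchroman-4-one
Product: 22 (2R,3S)-6-(CbCH2)-5,7-dihydroxy-2,3-dimethylchroman-4-one
Conditions: KHF2, MeOH, rt
Reagents that add atoms: none
Why: Bifluoride cleaves aryl silyl ethers (fluoride desilylation) under weakly acidic conditions, so C3 next to the ketone is not exposed to base and the cis relationship should survive.

Step 16
Reactants: 22 (2R,3S)-6-(CbCH2)-5,7-dihydroxy-2,3-dimethylchroman-4-one; 23 (E)-cinnamaldehyde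
Product: 25 (2R,3S,10S)-6-(CbCH2)-5,8-dihydroxy-2,3-dimethyl-10-phenyl-2,3,9,10-tetrahydro-4H,8H-pyrano[2,3-f]chromen-4-one as a mixture of C8 lactol epimers, via hydroxy aldehyde 24 (not isolated)
Conditions: (S)-diphenylprolinol trimethylsilyl ether (20 mol%), PhCO2H (20 mol%), CH2Cl2, 0 °C → rt
Reagents that add atoms: none
Why: In this iminium-catalysed Friedel–Crafts conjugate addition C8 is the only free ring position, the diphenyl(silyloxy)methyl group of the (S)-catalyst blocks one face of the s-trans iminium ion so that the arene adds to the Si face of the β-carbon and sets C9 as S, and O7–H then closes the lactol.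

Step 17
Reactants: 25 (2R,3S,10S)-6-(CbCH2)-5,8-dihydroxy-2,3-dimethyl-10-phenyl-2,3,9,10-tetrahydro-4H,8H-pyrano[2,3-f]chromen-4-one
Product: 26 (2R,3S,10S)-6-(CbCH2)-5-hydroxy-2,3-dimethyl-10-phenyl-2,3,9,10-tetrahydro-4H,8H-pyrano[2,3-f]chromene-4,8-dione
Conditions: Dess–Martin periodinane, CH2Cl2, 0 °C → rt
Reagents that add atoms: none
Why: Periodinane oxidation of a lactol to the lactone is neutral to mildly acidic and converges both lactol epimers, while the remaining phenol is hydrogen-bonded, fully substituted and therefore resistant to oxidation.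

Step 18
Reactants: 26 (2R,3S,10S)-6-(CbCH2)-5-hydroxy-2,3-dimethyl-10-phenyl-2,3,9,10-tetrahydro-4H,8H-pyrano[2,3-f]chromene-4,8-dione
Product: 27 (2R,3S,6R,10S)-6-(CbCH2)-2,3-dimethyl-6-(3-methylbut-2-en-1-yl)-10-phenyl-2,3,9,10-tetrahydro-4H,8H-pyrano[2,3-f]chromene-4,5,8(6H)-trione
Conditions: Pd2(dba)3·CHCl3 (2.5 mol%), DACH-phenyl Trost ligand (7.5 mol%, its enantiomer chosen for the 6R product), prenyl tert-butyl carbonate (1.3 equiv), toluene, 0 °C → rt
Reagents that add atoms: tert-butyl (3-methylbut-2-en-1-yl) carbonate CC(C)=CCOC(=O)OC(C)(C)C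
Why: Proposed new method: zerovalent palladium ionises the prenyl carbonate with loss of CO2, the released tert-butoxide deprotonates O5–H, and the phenoxide, whose other free ring A oxygen (O7) is tied up in the lactone, attacks the unsubstituted terminus of the π-prenyl complex through C6 (ortho to O5) rather than through the angular and more hindered C8, giving the linear prenyl group and a cyclohexa-2,4-dienone whose C6 configuration (6R) is decided by the chiral ligand pocket, while O-prenylation is reversible under the catalyst; the closest known reactions are the palladium-catalysed asymmetric allylic dearomatisation of substituted naphthols and the palladium-catalysed dearomative allylation of acylphloroglucinols (Tsuji–Trost type), neither shown on a monophenolic lactone of this kind.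

Step 19
Reactants: 27 (2R,3S,6R,10S)-6-(CbCH2)-2,3-dimethyl-6-(3-methylbut-2-en-1-yl)-10-phenyl-2,3,9,10-tetrahydro-4H,8H-pyrano[2,3-f]chromene-4,5,8(6H)-trione
Product: 28 (3S)-3-[(2R,3S,6R)-6-(CbCH2)-4-hydroxy-2,3-dimethyl-6-(3-methylbut-2-en-1-yl)-5,7-dioxo-2,3,6,7-tetrahydro-5H-chromen-8-yl]-3-phenylpropanoic acid (CNP0328119.1)
Conditions: LiOH (3 equiv), THF/H2O, 0 °C; then 1 M HCl to pH 3
Reagents that add atoms: lithium hydroxide [Li+].[OH-]
Why: Saponification of the enol ester is easy because the C7 enolate is a vinylogous carboxylate leaving group, and the β-triketone anion formed at once protects C3–H from enolisation until acidification releases the acid in its enol form.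

**Compound list**

1 | (1S,5S)-(−)-verbenone, 4,6,6-trimethylbicyclo[3.1.1]hept-3-en-2-one | CC1=CC(=O)[C@H]2C[C@@H]1C2(C)C | starting material
2 | (1S,3R)-3-acetyl-2,2-dimethylcyclobutane-1-carboxylic acid | CC(=O)[C@@H]1C[C@H](C(=O)O)C1(C)C | intermediate
3 | (1S,3S)-2,2-dimethyl-3-(prop-1-en-2-yl)cyclobutane-1-carboxylic acid | C=C(C)[C@@H]1C[C@H](C(=O)O)C1(C)C | intermediate
4 | [(1S,3S)-2,2-dimethyl-3-(prop-1-en-2-yl)cyclobutyl]methanol | C=C(C)[C@@H]1C[C@H](CO)C1(C)C | intermediate
5 | (1S,3S)-1-(iodomethyl)-2,2-dimethyl-3-(prop-1-en-2-yl)cyclobutane | C=C(C)[C@@H]1C[C@H](CI)C1(C)C | intermediate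
6 | phloroglucinol, benzene-1,3,5-triol | Oc1cc(O)cc(O)c1 | starting material
7 | 5-ethoxybenzene-1,3-diol | CCOc1cc(O)cc(O)c1 | intermediate
8 | 1-ethoxy-3,5-bis(methoxymethoxy)benzene | CCOc1cc(OCOC)cc(OCOC)c1 | intermediate
9 | [4-ethoxy-2,6-bis(methoxymethoxy)phenyl]lithium | CCOc1cc(OCOC)c([Li])c(OCOC)c1 | intermediate (not isolated)
10 | 2-bromo-5-ethoxy-1,3-bis(methoxymethoxy)benzene | CCOc1cc(OCOC)c(Br)c(OCOC)c1 | intermediate
11 | {[(1S,3S)-2,2-dimethyl-3-(prop-1-en-2-yl)cyclobutyl]methyl}lithium | C=C(C)[C@@H]1C[C@H](C[Li])C1(C)C | intermediate (not isolated)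
12 | chloro{[(1S,3S)-2,2-dimethyl-3-(prop-1-en-2-yl)cyclobutyl]methyl}zinc | C=C(C)[C@@H]1C[C@H](C[Zn]Cl)C1(C)C | intermediate (not isolated)
13 | 2-{[(1R,3S)-2,2-dimethyl-3-(prop-1-en-2-yl)cyclobutyl]methyl}-5-ethoxy-1,3-bis(methoxymethoxy)benzene | C=C(C)[C@@H]1C[C@H](Cc2c(OCOC)cc(OCC)cc2OCOC)C1(C)C | intermediate
14 | [3-{[(1R,3S)-2,2-dimethyl-3-(prop-1-en-2-yl)cyclobutyl]methyl}-6-ethoxy-2,4-bis(methoxymethoxy)phenyl]lithium | C=C(C)[C@@H]1C[C@H](Cc2c(OCOC)c([Li])c(OCC)cc2OCOC)C1(C)C | intermediate (not isolated)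
15 | 1-[3-{[(1R,3S)-2,2-dimethyl-3-(prop-1-en-2-yl)cyclobutyl]methyl}-6-ethoxy-2,4-bis(methoxymethoxy)phenyl]propan-1-one | C=C(C)[C@@H]1C[C@H](Cc2c(OCOC)c(C(=O)CC)c(OCC)cc2OCOC)C1(C)C | intermediate
16 | 1-[3-{[(1R,3S)-2,2-dimethyl-3-(prop-1-en-2-yl)cyclobutyl]methyl}-6-ethoxy-2,4-dihydroxyphenyl]propan-1-one | C=C(C)[C@@H]1C[C@H](Cc2c(O)c(C(=O)CC)c(OCC)cc2O)C1(C)C | intermediate
17 | 1-[2,4-bis(tert-butyldimethylsilyloxy)-3-{[(1R,3S)-2,2-dimethyl-3-(prop-1-en-2-yl)cyclobutyl]methyl}-6-ethoxyphenyl]propan-1-one | C=C(C)[C@@H]1C[C@H](Cc2c(O[Si](C)(C)C(C)(C)C)c(C(=O)CC)c(OCC)cc2O[Si](C)(C)C(C)(C)C)C1(C)C | intermediate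
18 | lithium enolate of 17, lithium 1-aryl-prop-1-en-1-olate | C=C(C)[C@@H]1C[C@H](Cc2c(O[Si](C)(C)C(C)(C)C)c(C(O[Li])=CC)c(OCC)cc2O[Si](C)(C)C(C)(C)C)C1(C)C | intermediate (not isolated)
19 | 1-[2,4-bis(tert-butyldimethylsilyloxy)-3-{[(1R,3S)-2,2-dimethyl-3-(prop-1-en-2-yl)cyclobutyl]methyl}-6-ethoxyphenyl]-4,4,4-trifluoro-2-methylbutane-1,3-dione | C=C(C)[C@@H]1C[C@H](Cc2c(O[Si](C)(C)C(C)(C)C)c(C(=O)C(C)C(=O)C(F)(F)F)c(OCC)cc2O[Si](C)(C)C(C)(C)C)C1(C)C | intermediate
20 | 2-diazo-1-[2,4-bis(tert-butyldimethylsilyloxy)-3-{[(1R,3S)-2,2-dimethyl-3-(prop-1-en-2-yl)cyclobutyl]methyl}-6-ethoxyphenyl]propan-1-one | C=C(C)[C@@H]1C[C@H](Cc2c(O[Si](C)(C)C(C)(C)C)c(C(=O)C(C)=[N+]=[N-])c(OCC)cc2O[Si](C)(C)C(C)(C)C)C1(C)C | intermediate (key-step precursor)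
21 | (2R,3S)-5,7-bis(tert-butyldimethylsilyloxy)-6-{[(1R,3S)-2,2-dimethyl-3-(prop-1-en-2-yl)cyclobutyl]methyl}-2,3-dimethylchroman-4-one | C=C(C)[C@@H]1C[C@H](Cc2c(O[Si](C)(C)C(C)(C)C)c3C(=O)[C@@H](C)[C@@H](C)Oc3cc2O[Si](C)(C)C(C)(C)C)C1(C)C | intermediate (key-step product)
22 | (2R,3S)-6-{[(1R,3S)-2,2-dimethyl-3-(prop-1-en-2-yl)cyclobutyl]methyl}-5,7-dihydroxy-2,3-dimethylchroman-4-one | C=C(C)[C@@H]1C[C@H](Cc2c(O)c3C(=O)[C@@H](C)[C@@H](C)Oc3cc2O)C1(C)C | intermediate
23 | (E)-cinnamaldehyde | O=C/C=C/c1ccccc1 | starting material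
24 | (3S)-3-[(2R,3S)-6-{[(1R,3S)-2,2-dimethyl-3-(prop-1-en-2-yl)cyclobutyl]methyl}-5,7-dihydroxy-2,3-dimethyl-4-oxo-3,4-dihydro-2H-chromen-8-yl]-3-phenylpropanal | C=C(C)[C@@H]1C[C@H](Cc2c(O)c3C(=O)[C@@H](C)[C@@H](C)Oc3c([C@@H](CC=O)c3ccccc3)c2O)C1(C)C | intermediate (not isolated)
25 | (2R,3S,10S)-6-{[(1R,3S)-2,2-dimethyl-3-(prop-1-en-2-yl)cyclobutyl]methyl}-5,8-dihydroxy-2,3-dimethyl-10-phenyl-2,3,9,10-tetrahydro-4H,8H-pyrano[2,3-f]chromen-4-one, C8 lactol epimers | C=C(C)[C@@H]1C[C@H](Cc2c(O)c3C(=O)[C@@H](C)[C@@H](C)Oc3c4c2OC(O)C[C@H]4c5ccccc5)C1(C)C | intermediate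
26 | (2R,3S,10S)-6-{[(1R,3S)-2,2-dimethyl-3-(prop-1-en-2-yl)cyclobutyl]methyl}-5-hydroxy-2,3-dimethyl-10-phenyl-2,3,9,10-tetrahydro-4H,8H-pyrano[2,3-f]chromene-4,8-dione | C=C(C)[C@@H]1C[C@H](Cc2c(O)c3C(=O)[C@@H](C)[C@@H](C)Oc3c4c2OC(=O)C[C@H]4c5ccccc5)C1(C)C | intermediate
27 | (2R,3S,6R,10S)-6-{[(1R,3S)-2,2-dimethyl-3-(prop-1-en-2-yl)cyclobutyl]methyl}-2,3-dimethyl-6-(3-methylbut-2-en-1-yl)-10-phenyl-2,3,9,10-tetrahydro-4H,8H-pyrano[2,3-f]chromene-4,5,8(6H)-trione | C=C(C)[C@@H]1C[C@H](C[C@@]2(CC=C(C)C)C(=O)C3=C(O[C@H](C)[C@H](C)C3=O)C4=C2OC(=O)C[C@H]4c5ccccc5)C1(C)C | intermediate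
28 | (3S)-3-[(2R,3S,6R)-6-{[(1R,3S)-2,2-dimethyl-3-(prop-1-en-2-yl)cyclobutyl]methyl}-4-hydroxy-2,3-dimethyl-6-(3-methylbut-2-en-1-yl)-5,7-dioxo-2,3,6,7-tetrahydro-5H-chromen-8-yl]-3-phenylpropanoic acid | C=C(C)[C@@H]1C[C@H](C[C@@]2(CC=C(C)C)C(=O)C3=C(O)[C@@H](C)[C@@H](C)OC3=C([C@@H](CC(=O)O)c3ccccc3)C2=O)C1(C)C | target

**Step count and risks**

Total step count: 19. Longest linear sequence: 16 steps (steps 1–4 and 8–19, from verbenone).

Steps most likely to fail:

Step 18 (proposed new method). The phenoxide may be prenylated on O5, at the branched allyl terminus or through C8 instead of C6, and the ligand may discriminate poorly between the two faces of C6. The fallback uses known chemistry, sets out from 26 and comes back at 28, bypassing 27. Aqueous LiOH in THF opens the lactone to the trianion of (3S)-3-[(2R,3S)-6-(CbCH2)-5,7-dihydroxy-2,3-dimethyl-4-oxo-3,4-dihydro-2H-chromen-8-yl]-3-phenylpropanoic acid F1. This is C-alkylated with prenyl bromide at 0 °C at C6, the carbon flanked by two phenoxides, in the classical alkylative dearomatisation of acylphloroglucinols. Acidification should give 28 together with its C6 epimer F2, to be separated by preparative HPLC.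

Step 14. The catalyst may select poorly between the two methylene hydrogens at C2, and the kinetic cis product may drift to trans by enolisation at C3 during isolation. The fallback sets out from 20 and comes back at 21, setting the two centres by a different reaction. Ring B is closed through the same C–H insertion with achiral Rh2(OAc)4, without regard to configuration, to give the C2/C3 stereoisomer mixture of the chromanone F3. DDQ in dioxane dehydrogenates this to the 2,3-dimethylchromone F4, which erases both centres. Copper hydride 1,4-reduction [Cu(OAc)2, (S)-p-Tol-BINAP or its antipode as needed for 2R, polymethylhydrosiloxane, t-BuOH, toluene] then sets C2 by ligand control, and kinetic protonation of the enolate on the face away from the C2 methyl sets C3 cis.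

Step 16. C8 of the acyl-deactivated ring may add too slowly to the iminium ion, so that 1,2-addition or catalyst decomposition takes over. The fallback sets out from 22 and comes back at 26, bypassing 25 and step 17. Yb(OTf)3-catalysed Friedel–Crafts addition of 22 to 5-benzylidene-2,2-dimethyl-1,3-dioxane-4,6-dione in MeNO2 gives the Meldrum's acid adduct F5. This lactonises on O7 with loss of acetone to the 3-carboxy lactone F6, which decarboxylates on warming to 26 and its C10 epimer F7; the epimer is removed by chromatography.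

Further compounds
F1 | step 18 | (3S)-3-[(2R,3S)-6-{[(1R,3S)-2,2-dimethyl-3-(prop-1-en-2-yl)cyclobutyl]methyl}-5,7-dihydroxy-2,3-dimethyl-4-oxo-3,4-dihydro-2H-chromen-8-yl]-3-phenylpropanoic acid | C=C(C)[C@@H]1C[C@H](Cc2c(O)c3C(=O)[C@@H](C)[C@@H](C)Oc3c([C@@H](CC(=O)O)c3ccccc3)c2O)C1(C)C
F2 | step 18 | C6 epimer of 28, (3S)-3-[(2R,3S,6S)-6-{[(1R,3S)-2,2-dimethyl-3-(prop-1-en-2-yl)cyclobutyl]methyl}-4-hydroxy-2,3-dimethyl-6-(3-methylbut-2-en-1-yl)-5,7-dioxo-2,3,6,7-tetrahydro-5H-chromen-8-yl]-3-phenylpropanoic acid | C=C(C)[C@@H]1C[C@H](C[C@]2(CC=C(C)C)C(=O)C3=C(O)[C@@H](C)[C@@H](C)OC3=C([C@@H](CC(=O)O)c3ccccc3)C2=O)C1(C)C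
F3 | step 14 | 5,7-bis(tert-butyldimethylsilyloxy)-6-{[(1R,3S)-2,2-dimethyl-3-(prop-1-en-2-yl)cyclobutyl]methyl}-2,3-dimethylchroman-4-one, mixture of C2/C3 stereoisomers | C=C(C)[C@@H]1C[C@H](Cc2c(O[Si](C)(C)C(C)(C)C)c3C(=O)C(C)C(C)Oc3cc2O[Si](C)(C)C(C)(C)C)C1(C)C
F4 | step 14 | 5,7-bis(tert-butyldimethylsilyloxy)-6-{[(1R,3S)-2,2-dimethyl-3-(prop-1-en-2-yl)cyclobutyl]methyl}-2,3-dimethyl-4H-chromen-4-one | C=C(C)[C@@H]1C[C@H](Cc2c(O[Si](C)(C)C(C)(C)C)c3C(=O)C(C)=C(C)Oc3cc2O[Si](C)(C)C(C)(C)C)C1(C)C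
F5 | step 16 | 5-{[(2R,3S)-6-{[(1R,3S)-2,2-dimethyl-3-(prop-1-en-2-yl)cyclobutyl]methyl}-5,7-dihydroxy-2,3-dimethyl-4-oxo-3,4-dihydro-2H-chromen-8-yl](phenyl)methyl}-2,2-dimethyl-1,3-dioxane-4,6-dione, both C9 epimers | C=C(C)[C@@H]1C[C@H](Cc2c(O)c3C(=O)[C@@H](C)[C@@H](C)Oc3c(C(c4ccccc4)C5C(=O)OC(C)(C)OC5=O)c2O)C1(C)C
F6 | step 16 | (2R,3S)-6-{[(1R,3S)-2,2-dimethyl-3-(prop-1-en-2-yl)cyclobutyl]methyl}-5-hydroxy-2,3-dimethyl-4,8-dioxo-10-phenyl-2,3,9,10-tetrahydro-4H,8H-pyrano[2,3-f]chromene-9-carboxylic acid, C9/C10 stereoisomers | C=C(C)[C@@H]1C[C@H](Cc2c(O)c3C(=O)[C@@H](C)[C@@H](C)Oc3c4c2OC(=O)C(C(=O)O)C4c5ccccc5)C1(C)C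
F7 | step 16 | C10 epimer of 26, (2R,3S,10R)-6-{[(1R,3S)-2,2-dimethyl-3-(prop-1-en-2-yl)cyclobutyl]methyl}-5-hydroxy-2,3-dimethyl-10-phenyl-2,3,9,10-tetrahydro-4H,8H-pyrano[2,3-f]chromene-4,8-dione | C=C(C)[C@@H]1C[C@H](Cc2c(O)c3C(=O)[C@@H](C)[C@@H](C)Oc3c4c2OC(=O)C[C@@H]4c5ccccc5)C1(C)C
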